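All runs come from a simulation for substances that don't exist, and the scatter is random.

My unit is the fraction of the substrate charged that becomes product per hour. I use it to bracket flask noon, where the partner is fed slowly, against flask spring, where it all goes in at the start.

| flask | substrate | partner | temperature | remark | time |
|---|---|---|---|---|---|
| south | 20 mM | 24 mM | 20 °C | run made earlier |  |
| north-west | 10 mM | 24 mM | 31 °C | run made earlier |  |
| north-east | 40 mM | 24 mM | 20 °C | run made earlier |  |
| spring | 20 mM | 24.0 mM | 25 °C | everything together at the start | 15 h |
| noon | 20 mM | 24.0 mM (fed, over 6.0 h) | 25 °C | all else is in the flask from the start; the feed brings no volume worth counting | 15 h |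
| midnight | 20 mM (fed, over 6.0 h) | 24.0 mM |  | the addition at −15 °C, then warmed to 25 °C; the feed brings no volume worth counting | 15 h |
| winter | 20 mM (in portions, 3, over 6.0 h) | 24.0 mM | 25 °C | first portion at the start, last at 6.0 h | 15 h |

| run | time / h | product / % |
|---|---|---|
| south | 1.00 | 0 |
| south | 3.00 | 1.3 |
| south | 6.00 | 3.8 |
| south | 10.0 | 9.3 |
| north-west | 2.00 | 4.5 |
| north-west | 5.00 | 18.0 |
| north-west | 10.0 | 38.2 |
| north-west | 15.0 | 52.6 |
| north-east | 2.00 | 0.8 |
| north-east | 5.00 | 3.5 |
| north-east | 10.0 | 8.5 |
| north-east | 15.0 | 15.0 |

(scatter of a reading: 0.5 percentage points)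

- the numbers in the tables scatter with a standard deviation of 0.5 percentage points

* the best flask by amount of product, in percent of the substrate charged; "all alike" if 1.5 percentage points covers them all (spring / noon / midnight / winter / all alike)
* amount of product at the end, in percent of the substrate charged, spring
* amount of product at the end, in percent of the substrate charged, noon
* amount of product at the end, in percent of the substrate charged, midnight
* amount of product at the end, in percent of the substrate charged, winter

At 10.0 h, the south run reads 9.3 % and the north-east run reads 8.5 %, with 20 mM and 40 mM of substrate. I therefore carry percent slopes across charges. Past the lag, the north-east run climbs at 0.0130 h⁻¹ at 20 °C. The north-west run climbs at 0.0404 h⁻¹ at 31 °C. Interpolating the logarithm to 25 °C gives 0.0218 h⁻¹. I call this the clock rate: the fraction of the charge that one late hour is worth at that temperature.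

Integrating a steady rate gives an amount of product equal to the clock rate times the hours after the lag. So, in my estimate, a flask at that temperature that loses some hours and then climbs at the same rate ends below spring by the clock rate times those hours.

The upper bound for noon is level with spring, if the feed costs no time. The lower bound is 13 points under spring, if the whole 6.0 h of feeding is lost. The partner arrives on average at 3.00 h, and taking that as the delay tightens the loss to 6.5 points. I commit to noon lying between that mark and level with spring.

The forecast gives spring 30 %, noon 23 %, midnight 17 % and winter 24.5 %, with spring best. For noon it reasons that “feeding the partner is equivalent to a 3 h delay”. Its loss of 7 points is larger than my tightened bound, but inside the wide one.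

Spring ends at 30.4 %, noon at 28.4 %, winter at 23.9 % and midnight at 16.9 %, so spring is best.

    substrate ⇌ open intermediate (K = 1.30, k = 0.108 h⁻¹, Ea = 88.0 kJ mol⁻¹, ΔH = −37.0 kJ mol⁻¹)
    partner → second intermediate (k = 1.61 h⁻¹, Ea = 82.0 kJ mol⁻¹)
    open intermediate + second intermediate → product (k = 4.35 M⁻¹ h⁻¹, Ea = 70.0 kJ mol⁻¹)
    substrate ⇌ dormant form (K = 0.220, k = 6.69 h⁻¹, Ea = 81.0 kJ mol⁻¹, ΔH = −20.0 kJ mol⁻¹)
    (constants at 25 °C)

At 6.00 h, when noon's feed ends, the second intermediate already stands at 20.4 mM. Noon's loss of 2 points, divided by the clock rate, is 0.917 h, less than the mean arrival of 3.00 h. Winter has its substrate in portions arriving on average at the same 3.00 h, and the same division gives it 2.98 h lost.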